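**Retrosynthetic overview**
- Platanetin is 3,5,7,8-tetrahydroxy-6-prenylflavone; the C8 hydroxyl (Elbs oxidation para to the 5-OH) and the C3 hydroxyl (C3 lithiation, borylation, oxidation) are added last, leading back to 5,7-bis(methoxymethoxy)-6-prenylflavone 15.
- The strategy rests on ring A carrying O1 (on C8a) and the C4 carbonyl (on C4a) at neighbouring carbons, with the C5 oxygen directly beside C4a. A C4a–C8a aryne polarised by that C5 oxygen can therefore take up the carboxyl oxygen of 3-phenylpropiolic acid at C8a and its acyl carbon at C4a, and the O1–C2 bond then closes ring C.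
- Aryne precursor 11 (ortho-silylaryl triflate) comes from the C2-symmetric phenol 7 by ortho-bromination and a retro-Brook/triflation sequence; 7 comes from phloroglucinol by bis-MOM protection, silylation and lithiation–prenylation between the two MOM ethers.
- Ring order: ring A is bought (phloroglucinol), ring B arrives with phenylpropiolic acid, ring C is formed in the key step.

Key step: step 7

Remark: flavone numbering (O1, C2, C3, C4, C4a, C5–C8, C8a) is used throughout; the target has no stereocentre and the prenyl double bond is trisubstituted with two identical methyl groups, so no configuration has to be set.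

**Route**

Step 1
Reactants: 1 phloroglucinol (benzene-1,3,5-triol)
Product: 2 3,5-bis(methoxymethoxy)phenol
Conditions: MOMCl (2.0 equiv), i-Pr2NEt, CH2Cl2–DMF, 0 °C to rt; chromatography to remove mono- and tris-ethers
Reagents that add atoms: chloromethyl methyl ether, COCCl
Why: O-alkylation of two of the three equivalent phenols with an alkoxymethyl chloride should give the bis-acetal as the main component of a statistical mixture that is separable by polarity.

Step 2
Reactants: 2 3,5-bis(methoxymethoxy)phenol
Product: 3 [3,5-bis(methoxymethoxy)phenoxy]tri(propan-2-yl)silane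
Conditions: TIPSCl, imidazole, DMF, rt
Reagents that add atoms: chlorotri(propan-2-yl)silane, CC(C)[Si](Cl)(C(C)C)C(C)C
Why: Imidazole-mediated silylation of the phenol installs a bulky, non-coordinating silyl ether that tolerates n-BuLi and does not direct metalation.

Step 3
Reactants: 3 [3,5-bis(methoxymethoxy)phenoxy]tri(propan-2-yl)silane; 4 prenyl bromide (1-bromo-3-methylbut-2-ene)
Product: 6 [3,5-bis(methoxymethoxy)-4-(3-methylbut-2-enyl)phenoxy]tri(propan-2-yl)silane, via 4-lithio arene 5 (not isolated)
Conditions: n-BuLi, THF, 0 °C to rt; CuI (10 mol %), 4, −78 °C to rt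
Reagents that add atoms: none
Why: Directed ortho-metalation should occur at the carbon flanked by both chelating MOM ethers rather than beside the hindered silyl ether, and copper-catalysed SN2 allylation of the aryllithium gives the linear prenyl group.

Step 4
Reactants: 6 [3,5-bis(methoxymethoxy)-4-(3-methylbut-2-enyl)phenoxy]tri(propan-2-yl)silane
Product: 7 3,5-bis(methoxymethoxy)-4-(3-methylbut-2-enyl)phenol
Conditions: n-Bu4NF, AcOH, THF, 0 °C
Reagents that add atoms: none
Why: Fluoride-induced cleavage of the aryl silyl ether, buffered with acetic acid so that the electron-rich phenoxide is protonated at once, should leave the MOM acetals and the alkene untouched.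

Step 5
Reactants: 7 3,5-bis(methoxymethoxy)-4-(3-methylbut-2-enyl)phenol
Product: 8 2-bromo-3,5-bis(methoxymethoxy)-4-(3-methylbut-2-enyl)phenol
Conditions: NBS (1.0 equiv, slow addition), CH2Cl2, −78 °C
Reagents that add atoms: N-bromosuccinimide, O=C1CCC(=O)N1Br
Why: Electrophilic aromatic bromination of a phloroglucinol-type ring is very fast at low temperature, the two open ring positions are equivalent by symmetry and ortho to the hydroxyl, and the arene should outpace the trisubstituted alkene.

Step 6
Reactants: 8 2-bromo-3,5-bis(methoxymethoxy)-4-(3-methylbut-2-enyl)phenol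
Product: 11 3,5-bis(methoxymethoxy)-4-(3-methylbut-2-enyl)-2-(trimethylsilyl)phenyl trifluoromethanesulfonate, via aryl trimethylsilyl ether 9 (not isolated), via lithium 2-silylphenolate 10 (not isolated)
Conditions: (Me3Si)2NH, THF, 70 °C, then evaporation; n-BuLi, THF, −100 to −80 °C; Tf2O, −100 to −78 °C; cold aq NaHCO3
Reagents that add atoms: hexamethyldisilazane, C[Si](C)(C)N[Si](C)(C)C; trifluoromethanesulfonic anhydride, O=S(=O)(OS(=O)(=O)C(F)(F)F)C(F)(F)F
Why: O-silylation, bromine–lithium exchange and the ensuing retro-Brook 1,3 O-to-C silyl shift place the trimethylsilyl group on the carbon between the oxygen and the MOM ether, and the released phenoxide is trapped as the triflate in the standard one-pot route to ortho-silylaryl triflates.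

Step 7
Reactants: 11 3,5-bis(methoxymethoxy)-4-(3-methylbut-2-enyl)-2-(trimethylsilyl)phenyl trifluoromethanesulfonate; 12 3-phenylpropiolic acid
Product: 15 5,7-bis(methoxymethoxy)-6-(3-methylbut-2-enyl)-2-phenylchromen-4-one, via aryne 13 (not isolated), via ortho-hydroxyaryl ynone 14 (not isolated)
Conditions: 12 (1.2 equiv), CsF (4 equiv), THF, 125 °C, sealed tube
Reagents that add atoms: none
Why: Fluoride attack on silicon expels triflate and releases aryne 13; the cesium carboxylate of 12 adds through oxygen to C8a, the aryl anion left at C4a attacks the neighbouring ester carbonyl through a four-membered alkoxide, and C–O cleavage gives the ortho-acyl phenoxide of ynone 14. The closest known reaction type is the fluoride-induced insertion of arynes into the C–O bond of carboxylic acids, which with arylpropiolic acids runs on to flavones. Ring C then closes by 6-endo-dig oxa-Michael addition of the C8a phenoxide to the ynone terminus C2 (O1–C2 bond), and protonation at C3 gives the 4-pyranone. No stereocentre is formed. The step needs regioselective addition to the aryne, acyl transfer faster than protonation of the aryl anion, and 6-endo rather than 5-exo closure: the methoxymethoxy group on C5 distorts the aryne so that C8a is the more electrophilic and less hindered terminus and stabilises the anion at C4a, the high temperature and the low concentration of free acid favour acyl migration, and the Michael polarisation of the ynone directs the phenoxide to C2.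

Step 8
Reactants: 15 5,7-bis(methoxymethoxy)-6-(3-methylbut-2-enyl)-2-phenylchromen-4-one
Product: 18 3-hydroxy-5,7-bis(methoxymethoxy)-6-(3-methylbut-2-enyl)-2-phenylchromen-4-one, via 3-lithioflavone 16 (not isolated), via lithium trimethoxyborate 17 (not isolated)
Conditions: LiN(i-Pr)2 (1.5 equiv), THF, −78 °C; B(OMe)3, −78 to 0 °C; AcOH, 30% H2O2, 0 °C to rt
Reagents that add atoms: hydrogen peroxide, OO
Why: The carbonyl-assisted deprotonation of flavones at C3 by a hindered lithium amide, borylation of the vinyllithium and oxidative C–B to C–O conversion is an established flavone-to-flavonol sequence, and dilute peroxide under these conditions should not epoxidise the prenyl alkene.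

Step 9
Reactants: 18 3-hydroxy-5,7-bis(methoxymethoxy)-6-(3-methylbut-2-enyl)-2-phenylchromen-4-one
Product: 19 3,5,7-trihydroxy-6-(3-methylbut-2-enyl)-2-phenylchromen-4-one
Conditions: 3 M HCl, MeOH, 50 °C
Reagents that add atoms: none
Why: Acid-catalysed acetal exchange with methanol removes both MOM groups under conditions that are commonly used on ortho-prenylphenols without chroman formation.

Step 10
Reactants: 19 3,5,7-trihydroxy-6-(3-methylbut-2-enyl)-2-phenylchromen-4-one
Product: 20 5-hydroxy-3,7-bis(methoxymethoxy)-6-(3-methylbut-2-enyl)-2-phenylchromen-4-one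
Conditions: MOMCl (2.2 equiv), i-Pr2NEt, CH2Cl2–DMF, 0 °C to rt
Reagents that add atoms: chloromethyl methyl ether, COCCl
Why: Selective O-alkylation should protect the acidic 7-OH and the 3-OH while the 5-OH, hydrogen-bonded to the C4 carbonyl and flanked by the prenyl group, stays free; the 3-oxygen has to be masked because a free flavonolate is degraded by persulfate in alkali.

Step 11
Reactants: 20 5-hydroxy-3,7-bis(methoxymethoxy)-6-(3-methylbut-2-enyl)-2-phenylchromen-4-one
Product: 22 platanetin (3,5,7,8-tetrahydroxy-6-(3-methylbut-2-enyl)-2-phenylchromen-4-one), via potassium 8-sulfate 21 (not isolated)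
Conditions: K2S2O8 (1.0 equiv), aq KOH, pyridine, 15 °C to rt; then HCl, MeOH, 50 °C, argon
Reagents that add atoms: potassium peroxodisulfate, [K+].[K+].[O-]S(=O)(=O)OOS(=O)(=O)[O-]
Why: In the Elbs persulfate oxidation the 5-phenoxide attacks the peroxide oxygen through its para carbon C8, the only open position of ring A, as known for 5-hydroxy-3,7-dialkoxyflavones, and the acidic methanolysis then cleaves the aryl sulfate and both MOM ethers to give the target.

**Compound list**
1 | phloroglucinol (benzene-1,3,5-triol) | Oc1cc(O)cc(O)c1 | starting material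
2 | 3,5-bis(methoxymethoxy)phenol | COCOc1cc(O)cc(OCOC)c1 | intermediate
3 | [3,5-bis(methoxymethoxy)phenoxy]tri(propan-2-yl)silane | COCOc1cc(OCOC)cc(O[Si](C(C)C)(C(C)C)C(C)C)c1 | intermediate
4 | prenyl bromide (1-bromo-3-methylbut-2-ene) | CC(C)=CCBr | starting material
5 | [2,6-bis(methoxymethoxy)-4-(triisopropylsilyloxy)phenyl]lithium (not isolated) | COCOc1cc(O[Si](C(C)C)(C(C)C)C(C)C)cc(OCOC)c1[Li] | intermediate
6 | [3,5-bis(methoxymethoxy)-4-(3-methylbut-2-enyl)phenoxy]tri(propan-2-yl)silane | CC(C)=CCc1c(OCOC)cc(O[Si](C(C)C)(C(C)C)C(C)C)cc1OCOC | intermediate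
7 | 3,5-bis(methoxymethoxy)-4-(3-methylbut-2-enyl)phenol | CC(C)=CCc1c(OCOC)cc(O)cc1OCOC | intermediate
8 | 2-bromo-3,5-bis(methoxymethoxy)-4-(3-methylbut-2-enyl)phenol | CC(C)=CCc1c(OCOC)cc(O)c(Br)c1OCOC | intermediate
9 | [2-bromo-3,5-bis(methoxymethoxy)-4-(3-methylbut-2-enyl)phenoxy]trimethylsilane (not isolated) | CC(C)=CCc1c(OCOC)cc(O[Si](C)(C)C)c(Br)c1OCOC | intermediate
10 | lithium 3,5-bis(methoxymethoxy)-4-(3-methylbut-2-enyl)-2-(trimethylsilyl)phenolate (not isolated) | CC(C)=CCc1c(OCOC)cc([O-])c([Si](C)(C)C)c1OCOC.[Li+] | intermediate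
11 | 3,5-bis(methoxymethoxy)-4-(3-methylbut-2-enyl)-2-(trimethylsilyl)phenyl trifluoromethanesulfonate | CC(C)=CCc1c(OCOC)cc(OS(=O)(=O)C(F)(F)F)c([Si](C)(C)C)c1OCOC | intermediate
12 | 3-phenylpropiolic acid (3-phenylprop-2-ynoic acid) | OC(=O)C#Cc1ccccc1 | starting material
13 | 3,5-bis(methoxymethoxy)-4-(3-methylbut-2-enyl)benzyne, triple bond between the former C1 and C2 of 11 (not isolated) | CC(C)=CCC1=C(OCOC)C#CC=C1OCOC | intermediate
14 | 1-[6-hydroxy-2,4-bis(methoxymethoxy)-3-(3-methylbut-2-enyl)phenyl]-3-phenylprop-2-yn-1-one (not isolated) | CC(C)=CCc1c(OCOC)cc(O)c(C(=O)C#Cc2ccccc2)c1OCOC | intermediate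
15 | 5,7-bis(methoxymethoxy)-6-(3-methylbut-2-enyl)-2-phenylchromen-4-one | CC(C)=CCc1c(OCOC)cc2oc(-c3ccccc3)cc(=O)c2c1OCOC | intermediate
16 | 3-lithio-5,7-bis(methoxymethoxy)-6-(3-methylbut-2-enyl)-2-phenylchromen-4-one (not isolated) | CC(C)=CCc1c(OCOC)cc2oc(-c3ccccc3)c([Li])c(=O)c2c1OCOC | intermediate
17 | lithium trimethoxy[5,7-bis(methoxymethoxy)-6-(3-methylbut-2-enyl)-4-oxo-2-phenylchromen-3-yl]borate (not isolated) | CC(C)=CCc1c(OCOC)cc2oc(-c3ccccc3)c([B-](OC)(OC)OC)c(=O)c2c1OCOC.[Li+] | intermediate
18 | 3-hydroxy-5,7-bis(methoxymethoxy)-6-(3-methylbut-2-enyl)-2-phenylchromen-4-one | CC(C)=CCc1c(OCOC)cc2oc(-c3ccccc3)c(O)c(=O)c2c1OCOC | intermediate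
19 | 3,5,7-trihydroxy-6-(3-methylbut-2-enyl)-2-phenylchromen-4-one | CC(C)=CCc1c(O)cc2oc(-c3ccccc3)c(O)c(=O)c2c1O | intermediate
20 | 5-hydroxy-3,7-bis(methoxymethoxy)-6-(3-methylbut-2-enyl)-2-phenylchromen-4-one | CC(C)=CCc1c(OCOC)cc2oc(-c3ccccc3)c(OCOC)c(=O)c2c1O | intermediate
21 | potassium 5-hydroxy-3,7-bis(methoxymethoxy)-6-(3-methylbut-2-enyl)-4-oxo-2-phenylchromen-8-yl sulfate (not isolated) | CC(C)=CCc1c(OCOC)c(OS(=O)(=O)[O-])c2oc(-c3ccccc3)c(OCOC)c(=O)c2c1O.[K+] | intermediate
22 | platanetin (3,5,7,8-tetrahydroxy-6-(3-methylbut-2-enyl)-2-phenylchromen-4-one) | CC(C)=CCc1c(O)c(O)c2oc(-c3ccccc3)c(O)c(=O)c2c1O | target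

**Step count**
Total: 11 steps. Longest linear sequence: 11 steps, from phloroglucinol 1 to platanetin 22 (prenyl bromide 4 and 3-phenylpropiolic acid 12 enter as purchased materials).

**Steps most likely to fail**

1. Step 7 (aryne insertion and ring C closure). The aryl anion at C4a may be protonated before acyl transfer, which ends in simple O-arylation of the acid. The propiolate may lose CO2 at 125 °C, addition to the tetrasubstituted aryne may be slow, and the phenoxide may close 5-exo instead of 6-endo. Fallback by carbonyl addition, setting out from bromophenol 8 and returning at flavone 15: 8 is converted with n-BuLi (2.2 equiv, THF, −78 to 0 °C) into the O,C-dilithio species, which adds to 3-phenylprop-2-ynal at −78 °C to give racemic 2-(1-hydroxy-3-phenylprop-2-ynyl)-3,5-bis(methoxymethoxy)-4-(3-methylbut-2-enyl)phenol F1. MnO2 in CH2Cl2 at rt oxidises the benzylic propargylic alcohol to ynone 14, which is isolated here. K2CO3 in acetone then closes ring C by the same 6-endo oxa-Michael addition to give 15. The free phenol of 8 is the oxygen that becomes O1, so the regiochemistry of the flavone is fixed.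

2. Step 11 (Elbs oxidation and acid release). Conversion in persulfate oxidations is often incomplete, the prenyl double bond may be attacked by sulfate radicals, and the hot acid needed for the sulfate may cyclise the prenyl group onto a flanking hydroxyl. Fallback through the quinone, setting out from 20 and returning at 22: Teuber oxidation of 20 with Frémy's salt, (KSO3)2NO (2.2 equiv), in KH2PO4-buffered acetone–water at rt should give 3,7-bis(methoxymethoxy)-6-(3-methylbut-2-enyl)-2-phenylchromene-4,5,8-trione F2. Reduction with Na2S2O4 in EtOAc–water gives 5,8-dihydroxy-3,7-bis(methoxymethoxy)-6-(3-methylbut-2-enyl)-2-phenylchromen-4-one F3. Brief treatment with HCl in MeOH at 50 °C under argon removes the MOM groups to give 22; no aryl sulfate has to be hydrolysed, so the acid exposure is shorter.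

3. Step 5 (ring bromination). Bromine may add to the prenyl alkene, or the second ortho position may brominate as well. Fallback by carbamate-directed ortho-silylation, setting out from phenol 7 and returning at triflate 11:
   - 7 and isopropyl isocyanate (Et3N cat., CH2Cl2) give 3,5-bis(methoxymethoxy)-4-(3-methylbut-2-enyl)phenyl N-(propan-2-yl)carbamate F4.
   - N-silylation in the flask (Me3SiOTf 1.05 equiv, TMEDA, Et2O, 0 °C), ortho-lithiation (n-BuLi, TMEDA, −78 °C), quench with Me3SiCl and mild acidic work-up give 3,5-bis(methoxymethoxy)-4-(3-methylbut-2-enyl)-2-(trimethylsilyl)phenyl N-(propan-2-yl)carbamate F5. The silyl triflate is kept at one equivalent and 0 °C so that the MOM acetals are not activated.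
   - Et2NH and DBU in MeCN at 40 °C cleave the carbamate to 3,5-bis(methoxymethoxy)-4-(3-methylbut-2-enyl)-2-(trimethylsilyl)phenol F6.
   - PhNTf2 converts F6 into 11.

   Both ortho positions of F4 are equivalent and doubly activated by the carbamate and a MOM ether, so only one silyl regioisomer can form.

**Further compounds**
F1 | step 7 | 2-(1-hydroxy-3-phenylprop-2-ynyl)-3,5-bis(methoxymethoxy)-4-(3-methylbut-2-enyl)phenol (racemic) | CC(C)=CCc1c(OCOC)cc(O)c(C(O)C#Cc2ccccc2)c1OCOC
F2 | step 11 | 3,7-bis(methoxymethoxy)-6-(3-methylbut-2-enyl)-2-phenylchromene-4,5,8-trione | CC(C)=CCC1=C(OCOC)C(=O)C2=C(C1=O)C(=O)C(OCOC)=C(c3ccccc3)O2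
F3 | step 11 | 5,8-dihydroxy-3,7-bis(methoxymethoxy)-6-(3-methylbut-2-enyl)-2-phenylchromen-4-one | CC(C)=CCc1c(OCOC)c(O)c2oc(-c3ccccc3)c(OCOC)c(=O)c2c1O
F4 | step 5 | 3,5-bis(methoxymethoxy)-4-(3-methylbut-2-enyl)phenyl N-(propan-2-yl)carbamate | CC(C)=CCc1c(OCOC)cc(OC(=O)NC(C)C)cc1OCOC
F5 | step 5 | 3,5-bis(methoxymethoxy)-4-(3-methylbut-2-enyl)-2-(trimethylsilyl)phenyl N-(propan-2-yl)carbamate | CC(C)=CCc1c(OCOC)cc(OC(=O)NC(C)C)c([Si](C)(C)C)c1OCOC
F6 | step 5 | 3,5-bis(methoxymethoxy)-4-(3-methylbut-2-enyl)-2-(trimethylsilyl)phenol | CC(C)=CCc1c(OCOC)cc(O)c([Si](C)(C)C)c1OCOC
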